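**Retrosynthetic overview**

1. The C11/C12 epoxide comes last, from a hydroxyl-directed Sharpless epoxidation of the C13 allylic alcohol followed by inversion at C13; the C3 propionate comes from a reagent-controlled reduction of a C3 ketone.
2. Key disconnection: the cyclohexane ring is opened at C1–C15 and C4–C16 (retro-Diels–Alder) to one fourteen-membered carbocycle that holds a 2-silyloxy-1,3-diene (C1=C2–C3(OSiEt3)=C4) in the ring and a terminal allene (C16=C15=C17H2) on C7. The enabling feature is the cyclohexane ring itself: its exocyclic methylene on C15, next to the ring-fusion CH (C16), is the unused π bond of an allene, and its oxygen on C3, between C2H2 and quaternary C4, is the enol-ether carbon of a siloxydiene.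
3. The diene geometry is set by 1,4-hydrosilylation of a macrocyclic cross-conjugated dienone; the fourteen-membered ring is closed at C3–C4 by a Nozaki–Hiyama–Kishi reaction of a 2-iodoalkene with an enal.
4. The open chain grows from a cis-γ-lactone: crotylboration (C8, C9), lactone alkylation (C7), Wittig olefination (C11=C12), allylboration (C13), cross-metathesis (C1=C2); the lactone carbonyl becomes the allene (lactol, alkyne, allene).
5. Ring order: fourteen-membered ring (step 18); then cyclohexane and cyclopentane in one step, which turns the fourteen-membered ring into the eleven-membered ring (step 21); epoxide last (step 25).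

Key step: step 21

Position labels (target): cyclohexane = C15 (bears exocyclic C17H2), C1 (CH bearing C14H2), C2 (CH2), C3 (CH–O-propionyl), C4 (quaternary, CH3), C16 (ring-fusion CH); cyclopentane = C4, C5, C6, C7, C16; chain from C7 back to C1 = C8 (CH–CH3), C9 (CH–OAc), C10 (CH2), C11/C12 (epoxide, CH3 on C12), C13 (CH–OH), C14 (CH2). Target = (1R,3S,4S,7R,8S,9S,11S,12S,13R,16S).

Remark on the chemistry: the target is the threo (syn) epoxy alcohol, whereas metal-directed epoxidation of a 2-methyl allylic alcohol is erythro-selective; C13 is therefore carried as the (S)-epimer, used to direct the epoxidation, and inverted in the last step.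

**Route**

Step 1
Reactants: 1 3-[(tert-butyldimethylsilyl)oxy]propanal
Product: 2 (3S,4S)-1-[(tert-butyldimethylsilyl)oxy]-4-methylhex-5-en-3-ol
Conditions: (Z)-crotyl-B(Ipc)2 (Ipc from (−)-α-pinene, preformed from (+)-Ipc2BOMe), THF, −78 °C; then NaOH, H2O2, 0 °C to rt
Reagents that add atoms: (Z)-crotyldiisopinocampheylborane, C/C=C\CB([C@H]1C[C@H]2C[C@@H]([C@@H]1C)C2(C)C)[C@H]1C[C@H]2C[C@@H]([C@@H]1C)C2(C)C
Why: Brown crotylboration through a closed chair transition state; the (Z)-crotyl unit gives the syn methyl/hydroxyl pair and this Ipc series directs Re-face attack, which should set C8 and C9 as (S,S).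

Step 2
Reactants: 2 (3S,4S)-1-[(tert-butyldimethylsilyl)oxy]-4-methylhex-5-en-3-ol
Product: 4 (3S,4S)-6-[(tert-butyldimethylsilyl)oxy]-3-methylhexane-1,4-diol, via alkylborane 3 (not isolated)
Conditions: 9-BBN, THF, 0 °C to rt; then NaOH, H2O2, 0 °C
Reagents that add atoms: hydrogen peroxide, OO
Why: anti-Markovnikov hydroboration–oxidation of the terminal vinyl group; no stereocentre is touched.

Step 3
Reactants: 4 (3S,4S)-6-[(tert-butyldimethylsilyl)oxy]-3-methylhexane-1,4-diol
Product: 6 (4S,5S)-5-{2-[(tert-butyldimethylsilyl)oxy]ethyl}-4-methyloxolan-2-one (cis), via lactol 5 (not isolated)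
Conditions: TEMPO (cat.), PhI(OAc)2, CH2Cl2, rt
Reagents that add atoms: none
Why: oxoammonium oxidation is selective for the primary alcohol; the aldehyde closes to the lactol, which is oxidised on to the γ-lactone with both stereocentres intact.

Step 4
Reactants: 7 but-3-yn-1-ol
Product: 8 3-iodobut-3-en-1-ol
Conditions: NaI, Me3SiCl, H2O, MeCN, rt
Reagents that add atoms: sodium iodide, [Na+].[I-]
Why: Markovnikov hydroiodination of the terminal alkyne by HI generated in the flask gives the 2-iodo-1-alkene.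

Step 5
Reactants: 8 3-iodobut-3-en-1-ol
Product: 9 3-iodobut-3-en-1-yl trifluoromethanesulfonate
Conditions: Tf2O, 2,6-lutidine, CH2Cl2, −78 °C; used at once
Reagents that add atoms: triflic anhydride, O=S(=O)(OS(=O)(=O)C(F)(F)F)C(F)(F)F
Why: O-triflation makes the homoallylic carbon electrophilic enough to alkylate a lactone enolate at low temperature before elimination can compete.

Step 6
Reactants: 6 (4S,5S)-5-{2-[(tert-butyldimethylsilyl)oxy]ethyl}-4-methyloxolan-2-one; 9 3-iodobut-3-en-1-yl trifluoromethanesulfonate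
Product: 10 (3S,4S,5S)-5-{2-[(tert-butyldimethylsilyl)oxy]ethyl}-3-(3-iodobut-3-en-1-yl)-4-methyloxolan-2-one
Conditions: LiN(SiMe3)2, THF, −78 °C; then 9, DMPU, −78 to −40 °C
Reagents that add atoms: none
Why: lactone enolate alkylation; the electrophile should enter anti to the cis-disposed C8 methyl and C9 side chain, setting C7 trans to the methyl group.

Step 7
Reactants: 10 (3S,4S,5S)-5-{2-[(tert-butyldimethylsilyl)oxy]ethyl}-3-(3-iodobut-3-en-1-yl)-4-methyloxolan-2-one
Product: 11 (3S,4S,5S)-5-(2-hydroxyethyl)-3-(3-iodobut-3-en-1-yl)-4-methyloxolan-2-one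
Conditions: HF·pyridine, THF/pyridine, 0 °C to rt
Reagents that add atoms: none
Why: fluoride cleavage of the primary silyl ether; lactone and vinyl iodide are inert.

Step 8
Reactants: 11 (3S,4S,5S)-5-(2-hydroxyethyl)-3-(3-iodobut-3-en-1-yl)-4-methyloxolan-2-one
Product: 12 2-[(2S,3S,4S)-4-(3-iodobut-3-en-1-yl)-3-methyl-5-oxooxolan-2-yl]acetaldehyde
Conditions: Dess–Martin periodinane, CH2Cl2, 0 °C to rt
Reagents that add atoms: none
Why: Dess–Martin oxidation under neutral conditions should avoid β-elimination of the lactone oxygen.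

Step 9
Reactants: 12 2-[(2S,3S,4S)-4-(3-iodobut-3-en-1-yl)-3-methyl-5-oxooxolan-2-yl]acetaldehyde
Product: 13 (2E)-4-[(2S,3S,4S)-4-(3-iodobut-3-en-1-yl)-3-methyl-5-oxooxolan-2-yl]-2-methylbut-2-enal
Conditions: Ph3P=C(CH3)CHO, toluene, 80 °C
Reagents that add atoms: 2-(triphenylphosphoranylidene)propanal, CC(C=O)=P(c1ccccc1)(c1ccccc1)c1ccccc1
Why: Wittig olefination with a formyl-stabilised ylide is (E)-selective and gives the C11=C12 enal directly; the α-branched enal product should not react again.

Step 10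
Reactants: 13 (2E)-4-[(2S,3S,4S)-4-(3-iodobut-3-en-1-yl)-3-methyl-5-oxooxolan-2-yl]-2-methylbut-2-enal
Product: 14 (3S,4S,5S)-5-[(2E,4S)-4-hydroxy-3-methylhepta-2,6-dien-1-yl]-3-(3-iodobut-3-en-1-yl)-4-methyloxolan-2-one
Conditions: (−)-Ipc2B(allyl) (Ipc from (+)-α-pinene), Et2O, −78 °C; then NaBO3·4H2O, THF/H2O, rt
Reagents that add atoms: (−)-B-allyldiisopinocampheylborane, C=CCB([C@@H]1C[C@@H]2C[C@H]([C@H]1C)C2(C)C)[C@@H]1C[C@@H]2C[C@H]([C@H]1C)C2(C)C
Why: Brown allylboration; this Ipc series directs Si-face attack on the enal, which should set C13 as (S), the configuration needed for the directed epoxidation in step 25.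

Step 11
Reactants: 14 (3S,4S,5S)-5-[(2E,4S)-4-hydroxy-3-methylhepta-2,6-dien-1-yl]-3-(3-iodobut-3-en-1-yl)-4-methyloxolan-2-one
Product: 15 (3S,4S,5S)-5-{(2E,4S)-4-[(tert-butyldimethylsilyl)oxy]-3-methylhepta-2,6-dien-1-yl}-3-(3-iodobut-3-en-1-yl)-4-methyloxolan-2-one
Conditions: t-BuMe2SiOTf, 2,6-lutidine, CH2Cl2, −78 to 0 °C
Reagents that add atoms: tert-butyldimethylsilyl triflate, CC(C)(C)[Si](C)(C)OS(=O)(=O)C(F)(F)F
Why: silylation of the secondary alcohol with the silyl triflate.

Step 12
Reactants: 15 (3S,4S,5S)-5-{(2E,4S)-4-[(tert-butyldimethylsilyl)oxy]-3-methylhepta-2,6-dien-1-yl}-3-(3-iodobut-3-en-1-yl)-4-methyloxolan-2-one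
Product: 16 methyl (2E,5S,6E)-5-[(tert-butyldimethylsilyl)oxy]-8-[(2S,3S,4S)-4-(3-iodobut-3-en-1-yl)-3-methyl-5-oxooxolan-2-yl]-6-methylocta-2,6-dienoate
Conditions: methyl acrylate, RuCl2(H2IMes)(=CH-C6H4-2-O-i-Pr) (second-generation Hoveyda–Grubbs catalyst, 5 mol %), CH2Cl2, 40 °C
Reagents that add atoms: methyl acrylate, C=CC(=O)OC
Why: olefin cross-metathesis of the terminal alkene with an acrylate is (E)-selective; the trisubstituted alkene and the 1,1-disubstituted vinyl iodide are too hindered to enter the cycle.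

Step 13
Reactants: 16 methyl (2E,5S,6E)-5-[(tert-butyldimethylsilyl)oxy]-8-[(2S,3S,4S)-4-(3-iodobut-3-en-1-yl)-3-methyl-5-oxooxolan-2-yl]-6-methylocta-2,6-dienoate
Product: 17 (3S,4S,5S)-5-{(2E,4S,6E)-4-[(tert-butyldimethylsilyl)oxy]-8-hydroxy-3-methylocta-2,6-dien-1-yl}-3-(3-iodobut-3-en-1-yl)-4-methyloxolan-2-ol (lactol, both anomers)
Conditions: i-Bu2AlH (3.5 equiv), CH2Cl2, −78 °C; aqueous potassium sodium tartrate
Reagents that add atoms: none
Why: DIBAL-H reduction at −78 °C stops at the lactol for the γ-lactone (stable aluminium hemiacetal) while the enoate is reduced 1,2 to the allylic alcohol.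

Step 14
Reactants: 17 (3S,4S,5S)-5-{(2E,4S,6E)-4-[(tert-butyldimethylsilyl)oxy]-8-hydroxy-3-methylocta-2,6-dien-1-yl}-3-(3-iodobut-3-en-1-yl)-4-methyloxolan-2-ol
Product: 18 (2E,5S,6E,9S,10S,11S)-5-[(tert-butyldimethylsilyl)oxy]-11-ethynyl-14-iodo-6,10-dimethylpentadeca-2,6,14-triene-1,9-diol
Conditions: dimethyl (1-diazo-2-oxopropyl)phosphonate, K2CO3, MeOH, 0 °C to rt
Reagents that add atoms: Ohira–Bestmann reagent, CC(=O)C(=[N+]=[N-])P(=O)(OC)OC
Why: Seyferth–Gilbert homologation with the Ohira–Bestmann reagent on the lactol (masked aldehyde) gives the terminal alkyne and frees the C9 hydroxyl; the mild carbonate base should leave C7 unepimerised.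

Step 15
Reactants: 18 (2E,5S,6E,9S,10S,11S)-5-[(tert-butyldimethylsilyl)oxy]-11-ethynyl-14-iodo-6,10-dimethylpentadeca-2,6,14-triene-1,9-diol
Product: 20 (2E,5S,6E,9S,10S,11R)-5-[(tert-butyldimethylsilyl)oxy]-14-iodo-6,10-dimethyl-11-(propa-1,2-dien-1-yl)pentadeca-2,6,14-triene-1,9-diol, via propargylic amine 19 (not isolated)
Conditions: paraformaldehyde, CuI (0.5 equiv), (c-C6H11)2NH, 1,4-dioxane, reflux
Reagents that add atoms: formaldehyde (from paraformaldehyde), C=O
Why: Crabbé homologation; the Mannich base from alkyne, formaldehyde and amine undergoes copper-mediated 1,5-hydride transfer with loss of the imine to give the terminal allene, and without palladium the vinyl iodide should survive.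

Step 16
Reactants: 20 (2E,5S,6E,9S,10S,11R)-5-[(tert-butyldimethylsilyl)oxy]-14-iodo-6,10-dimethyl-11-(propa-1,2-dien-1-yl)pentadeca-2,6,14-triene-1,9-diol
Product: 21 (2E,5S,6E,9S,10S,11R)-5-[(tert-butyldimethylsilyl)oxy]-9-hydroxy-14-iodo-6,10-dimethyl-11-(propa-1,2-dien-1-yl)pentadeca-2,6,14-trienal
Conditions: MnO2, CH2Cl2, rt
Reagents that add atoms: none
Why: MnO2 oxidises only the primary allylic alcohol; the saturated C9 carbinol, the allene and the silyl ether are inert.

Step 17
Reactants: 21 (2E,5S,6E,9S,10S,11R)-5-[(tert-butyldimethylsilyl)oxy]-9-hydroxy-14-iodo-6,10-dimethyl-11-(propa-1,2-dien-1-yl)pentadeca-2,6,14-trienal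
Product: 22 (2E,5S,6E,9S,10S,11R)-9-acetoxy-5-[(tert-butyldimethylsilyl)oxy]-14-iodo-6,10-dimethyl-11-(propa-1,2-dien-1-yl)pentadeca-2,6,14-trienal
Conditions: Ac2O, pyridine, DMAP (cat.), CH2Cl2, 0 °C
Reagents that add atoms: acetic anhydride, CC(=O)OC(C)=O
Why: DMAP-catalysed acetylation of the only free hydroxyl installs the C9 acetate of the target.

Step 18
Reactants: 22 (2E,5S,6E,9S,10S,11R)-9-acetoxy-5-[(tert-butyldimethylsilyl)oxy]-14-iodo-6,10-dimethyl-11-(propa-1,2-dien-1-yl)pentadeca-2,6,14-trienal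
Product: 23 fourteen-membered carbocyclic bis-allylic alcohol: (E)-C1=C2, C3–OH (both epimers), exocyclic methylene on C4, allenyl on C7 (7R), CH3 on C8 (8S), OAc on C9 (9S), (E)-C11=C12(CH3), OSi-t-BuMe2 on C13 (13S)
Conditions: CrCl2 (10 equiv), NiCl2 (0.1 equiv), DMSO/THF 3:1, 0.003 M, rt
Reagents that add atoms: none
Why: Nozaki–Hiyama–Kishi macrocyclisation; nickel-catalysed formation of the alkenylchromium species from the 2-iodoalkene and its chemoselective 1,2-addition to the enal close the ring at C3–C4, and the C3 configuration is irrelevant.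

Step 19
Reactants: 23 fourteen-membered bis-allylic alcohol
Product: 24 fourteen-membered cross-conjugated dienone: C3 ketone flanked by (E)-C1=C2 and the C4 exocyclic methylene; other groups as in 23
Conditions: Dess–Martin periodinane, pyridine, CH2Cl2, 0 °C
Reagents that add atoms: none
Why: Dess–Martin oxidation of the bis-allylic alcohol under buffered conditions gives the acid-sensitive divinyl ketone.

Step 20
Reactants: 24 fourteen-membered cross-conjugated dienone
Product: 25 fourteen-membered triethylsilyl dienol ether: (E)-C1=C2–C3(OSiEt3)=C4(CH3), oxygen cis to the C4 methyl (C5 cis to C2); other groups as in 23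
Conditions: RhCl(PPh3)3 (3 mol %), Et3SiH (1.3 equiv), benzene, 50 °C; filtration through neutral alumina
Reagents that add atoms: triethylsilane, CC[SiH](CC)CC
Why: rhodium-catalysed 1,4-hydrosilylation of an enone; hydride goes to the unhindered methylene terminus of the s-cis α-methylene ketone, so oxygen and the new methyl end up cis on C3=C4, which places the methyl outside and the tether carbon C5 inside in the diene.

Step 21
Reactants: 25 fourteen-membered triethylsilyl dienol ether
Product: 27 tricyclic C3 ketone (1R,4S,7R,8S,9S,13S,16S): cis-fused cyclohexanone/cyclopentane with exocyclic methylene on C15, bridged from C1 to C7 by the chain C14–C13(OSi-t-BuMe2)–C12(CH3)=C11–C10–C9(OAc)–C8(CH3), via silyl enol ether cycloadduct 26 (not isolated)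
Conditions: toluene (0.005 M), 2,6-di-tert-butyl-4-methylphenol (cat.), 150 °C, sealed tube; then AcOH/THF/H2O 3:1:1, rt
Reagents that add atoms: none
Why: Thermal intramolecular Diels–Alder reaction in which the in-ring 2-silyloxy diene C1=C2–C3(OSiEt3)=C4 adds suprafacially across the proximal π bond C16=C15 of the pendant allene, forming C1–C15 and C4–C16 in one concerted step while the distal π bond survives as the exocyclic methylene; the closest known reaction types are intramolecular Diels–Alder reactions with allenes as dienophiles, those of (Z)-dienes on a three-atom tether, and transannular Diels–Alder reactions of fourteen-membered rings. The cyclohexene is closed by the [4+2] event itself, the cyclopentane (C4, C5, C6, C7, C16) by the three-atom tether C5–C6–C7 that joins the inside position of diene terminus C4 to dienophile carbon C16, and the eleven-membered ring is what remains of the fourteen-membered ring once C1–C15 exists. C1 and C4 are controlled by the diene geometry fixed in steps 12 and 20 (C14 and the C4 methyl both outside, hence cis), and C16 by the short tether, which can only span from the inside position of C4 to the exo position on C16 and so enforces the cis ring fusion with H16 cis to the methyl group. The absolute sense is relayed from C7: the seven-atom arm C8–C14 that leads back to C1 should let the allene reach only the diene face that puts C8 on the same side of the new cyclopentane as C15. The step needs periselectivity (proximal allene π bond, [4+2] rather than [1,5]-hydrogen shift of the (Z)-diene or [2+2]), which the tether length and the strain release of the allene should secure, and the facial selectivity just described, which the macrocycle secures.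

Step 22
Reactants: 27 tricyclic C3 ketone
Product: 28 tricyclic (3S)-alcohol, otherwise as 27
Conditions: (R)-2-methyl-CBS-oxazaborolidine (0.5 equiv), catecholborane, toluene, −78 to −40 °C
Reagents that add atoms: none
Why: Corey–Bakshi–Shibata reduction; the catalyst distinguishes quaternary C4 (large) from the C2 methylene (small) and should give the (3S)-alcohol, and catecholborane does not hydroborate the alkenes at low temperature.

Step 23
Reactants: 28 tricyclic (3S)-alcohol
Product: 29 tricyclic C3 propionate, C13 silyl ether (13S)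
Conditions: (EtCO)2O, DMAP, Et3N, CH2Cl2, rt to 40 °C
Reagents that add atoms: propanoic anhydride, CCC(=O)OC(=O)CC
Why: DMAP-catalysed acylation of the hindered secondary alcohol, the only free hydroxyl.

Step 24
Reactants: 29 tricyclic C3 propionate, C13 silyl ether
Product: 30 (13S)-allylic alcohol: the target skeleton with C11=C12 (E) alkene and 13-epi hydroxyl
Conditions: HF·pyridine, THF, 0 °C to rt
Reagents that add atoms: none
Why: fluoride cleavage of the silyl ether; esters and alkenes are inert.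

Step 25
Reactants: 30 (13S)-allylic alcohol
Product: 31 (11S,12S,13S)-epoxy alcohol (13-epimer of the target)
Conditions: Ti(O-i-Pr)4, L-(+)-diisopropyl tartrate, t-BuOOH, 4 Å molecular sieves, CH2Cl2, −20 °C
Reagents that add atoms: tert-butyl hydroperoxide, CC(C)(C)OO
Why: Sharpless epoxidation of a secondary allylic alcohol in the matched sense; with L-(+)-tartrate the (13S)-carbinol is the fast-reacting enantiomer and should give the erythro epoxy alcohol with oxygen on the required face (11S,12S), while the exocyclic methylene has no directing hydroxyl.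

Step 26
Reactants: 31 (11S,12S,13S)-epoxy alcohol
Product: 33 CNP0415604.1 (target, 13R), via inverted chloroacetate 32 (not isolated)
Conditions: PPh3, DIAD, ClCH2CO2H, toluene, 0 °C to rt; then K2CO3 (cat.), MeOH, −20 °C
Reagents that add atoms: chloroacetic acid, OC(=O)CCl
Why: Mitsunobu inversion; SN2 displacement of the oxyphosphonium by chloroacetate inverts C13 (erythro to threo), and the chloroacetate is methanolysed far faster than the acetate and propionate.

**Compound list**

1 | 3-[(tert-butyldimethylsilyl)oxy]propanal | O=CCCO[Si](C)(C)C(C)(C)C | starting material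
2 | (3S,4S)-1-[(tert-butyldimethylsilyl)oxy]-4-methylhex-5-en-3-ol | C=C[C@H](C)[C@@H](O)CCO[Si](C)(C)C(C)(C)C | intermediate
3 | B-alkyl-9-BBN adduct of 2 (boron on the terminal carbon) | C[C@@H](CCB1C2CCCC1CCC2)[C@@H](O)CCO[Si](C)(C)C(C)(C)C | intermediate
4 | (3S,4S)-6-[(tert-butyldimethylsilyl)oxy]-3-methylhexane-1,4-diol | OCC[C@H](C)[C@@H](O)CCO[Si](C)(C)C(C)(C)C | intermediate
5 | (4S,5S)-5-{2-[(tert-butyldimethylsilyl)oxy]ethyl}-4-methyloxolan-2-ol (lactol) | OC1C[C@H](C)[C@H](CCO[Si](C)(C)C(C)(C)C)O1 | intermediate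
6 | (4S,5S)-5-{2-[(tert-butyldimethylsilyl)oxy]ethyl}-4-methyloxolan-2-one | O=C1C[C@H](C)[C@H](CCO[Si](C)(C)C(C)(C)C)O1 | intermediate
7 | but-3-yn-1-ol | C#CCCO | starting material
8 | 3-iodobut-3-en-1-ol | C=C(I)CCO | intermediate
9 | 3-iodobut-3-en-1-yl trifluoromethanesulfonate | C=C(I)CCOS(=O)(=O)C(F)(F)F | intermediate
10 | (3S,4S,5S)-5-{2-[(tert-butyldimethylsilyl)oxy]ethyl}-3-(3-iodobut-3-en-1-yl)-4-methyloxolan-2-one | O=C1[C@@H](CCC(I)=C)[C@H](C)[C@H](CCO[Si](C)(C)C(C)(C)C)O1 | intermediate
11 | (3S,4S,5S)-5-(2-hydroxyethyl)-3-(3-iodobut-3-en-1-yl)-4-methyloxolan-2-one | O=C1[C@@H](CCC(I)=C)[C@H](C)[C@H](CCO)O1 | intermediate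
12 | 2-[(2S,3S,4S)-4-(3-iodobut-3-en-1-yl)-3-methyl-5-oxooxolan-2-yl]acetaldehyde | O=C1[C@@H](CCC(I)=C)[C@H](C)[C@H](CC=O)O1 | intermediate
13 | (2E)-4-[(2S,3S,4S)-4-(3-iodobut-3-en-1-yl)-3-methyl-5-oxooxolan-2-yl]-2-methylbut-2-enal | O=C1[C@@H](CCC(I)=C)[C@H](C)[C@H](C/C=C(\C)C=O)O1 | intermediate
14 | (3S,4S,5S)-5-[(2E,4S)-4-hydroxy-3-methylhepta-2,6-dien-1-yl]-3-(3-iodobut-3-en-1-yl)-4-methyloxolan-2-one | O=C1[C@@H](CCC(I)=C)[C@H](C)[C@H](C/C=C(\C)[C@@H](O)CC=C)O1 | intermediate
15 | tert-butyldimethylsilyl ether of 14 | O=C1[C@@H](CCC(I)=C)[C@H](C)[C@H](C/C=C(\C)[C@@H](O[Si](C)(C)C(C)(C)C)CC=C)O1 | intermediate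
16 | methyl (2E,5S,6E)-5-[(tert-butyldimethylsilyl)oxy]-8-[(2S,3S,4S)-4-(3-iodobut-3-en-1-yl)-3-methyl-5-oxooxolan-2-yl]-6-methylocta-2,6-dienoate | O=C1[C@@H](CCC(I)=C)[C@H](C)[C@H](C/C=C(\C)[C@@H](O[Si](C)(C)C(C)(C)C)C/C=C/C(=O)OC)O1 | intermediate
17 | (3S,4S,5S)-5-{(2E,4S,6E)-4-[(tert-butyldimethylsilyl)oxy]-8-hydroxy-3-methylocta-2,6-dien-1-yl}-3-(3-iodobut-3-en-1-yl)-4-methyloxolan-2-ol | OC1[C@@H](CCC(I)=C)[C@H](C)[C@H](C/C=C(\C)[C@@H](O[Si](C)(C)C(C)(C)C)C/C=C/CO)O1 | intermediate
18 | (2E,5S,6E,9S,10S,11S)-5-[(tert-butyldimethylsilyl)oxy]-11-ethynyl-14-iodo-6,10-dimethylpentadeca-2,6,14-triene-1,9-diol | C#C[C@@H](CCC(I)=C)[C@H](C)[C@@H](O)C/C=C(\C)[C@@H](O[Si](C)(C)C(C)(C)C)C/C=C/CO | intermediate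
19 | N,N-dicyclohexyl propargylic amine (Mannich base) of 18 | C(C#C[C@@H](CCC(I)=C)[C@H](C)[C@@H](O)C/C=C(\C)[C@@H](O[Si](C)(C)C(C)(C)C)C/C=C/CO)N(C1CCCCC1)C1CCCCC1 | intermediate
20 | (2E,5S,6E,9S,10S,11R)-5-[(tert-butyldimethylsilyl)oxy]-14-iodo-6,10-dimethyl-11-(propa-1,2-dien-1-yl)pentadeca-2,6,14-triene-1,9-diol | C=C=C[C@@H](CCC(I)=C)[C@H](C)[C@@H](O)C/C=C(\C)[C@@H](O[Si](C)(C)C(C)(C)C)C/C=C/CO | intermediate
21 | (2E,5S,6E,9S,10S,11R)-5-[(tert-butyldimethylsilyl)oxy]-9-hydroxy-14-iodo-6,10-dimethyl-11-(propa-1,2-dien-1-yl)pentadeca-2,6,14-trienal | C=C=C[C@@H](CCC(I)=C)[C@H](C)[C@@H](O)C/C=C(\C)[C@@H](O[Si](C)(C)C(C)(C)C)C/C=C/C=O | intermediate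
22 | (2E,5S,6E,9S,10S,11R)-9-acetoxy-5-[(tert-butyldimethylsilyl)oxy]-14-iodo-6,10-dimethyl-11-(propa-1,2-dien-1-yl)pentadeca-2,6,14-trienal | C=C=C[C@@H](CCC(I)=C)[C@H](C)[C@@H](OC(C)=O)C/C=C(\C)[C@@H](O[Si](C)(C)C(C)(C)C)C/C=C/C=O | intermediate
23 | fourteen-membered bis-allylic alcohol (7R,8S,9S,13S; C3 epimers) | OC1/C=C/C[C@H](O[Si](C)(C)C(C)(C)C)/C(C)=C/C[C@H](OC(C)=O)[C@@H](C)[C@@H](C=C=C)CCC1=C | intermediate
24 | fourteen-membered cross-conjugated dienone (7R,8S,9S,13S) | O=C1/C=C/C[C@H](O[Si](C)(C)C(C)(C)C)/C(C)=C/C[C@H](OC(C)=O)[C@@H](C)[C@@H](C=C=C)CCC1=C | intermediate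
25 | fourteen-membered triethylsilyl dienol ether (O cis to C4 methyl; 7R,8S,9S,13S) | C/C1=C(O[Si](CC)(CC)CC)/C=C/C[C@H](O[Si](C)(C)C(C)(C)C)/C(C)=C/C[C@H](OC(C)=O)[C@@H](C)[C@@H](C=C=C)CC1 | intermediate
26 | tricyclic triethylsilyl enol ether cycloadduct (C2=C3–OSiEt3; 1R,4S,7R,8S,9S,13S,16S) | C=C1[C@H]2C=C(O[Si](CC)(CC)CC)[C@@]3(C)CC[C@@H]([C@H](C)[C@@H](OC(C)=O)C/C=C(C)/[C@@H](O[Si](C)(C)C(C)(C)C)C2)[C@@H]13 | intermediate
27 | tricyclic C3 ketone | C=C1[C@H]2CC(=O)[C@@]3(C)CC[C@@H]([C@H](C)[C@@H](OC(C)=O)C/C=C(C)/[C@@H](O[Si](C)(C)C(C)(C)C)C2)[C@@H]13 | intermediate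
28 | tricyclic (3S)-alcohol | C=C1[C@H]2C[C@H](O)[C@@]3(C)CC[C@@H]([C@H](C)[C@@H](OC(C)=O)C/C=C(C)/[C@@H](O[Si](C)(C)C(C)(C)C)C2)[C@@H]13 | intermediate
29 | tricyclic C3 propionate, C13 silyl ether | C=C1[C@H]2C[C@H](OC(=O)CC)[C@@]3(C)CC[C@@H]([C@H](C)[C@@H](OC(C)=O)C/C=C(C)/[C@@H](O[Si](C)(C)C(C)(C)C)C2)[C@@H]13 | intermediate
30 | (13S)-allylic alcohol (11,12-alkene, 13-epi) | C=C1[C@H]2C[C@H](OC(=O)CC)[C@@]3(C)CC[C@@H]([C@H](C)[C@@H](OC(C)=O)C/C=C(C)/[C@@H](O)C2)[C@@H]13 | intermediate
31 | (11S,12S,13S)-epoxy alcohol (13-epi-target) | C=C1[C@H]2C[C@H](OC(=O)CC)[C@@]3(C)CC[C@@H]([C@H](C)[C@@H](OC(C)=O)C[C@@H]4O[C@@]4(C)[C@@H](O)C2)[C@@H]13 | intermediate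
32 | (13R)-chloroacetate of the target | C=C1[C@H]2C[C@H](OC(=O)CC)[C@@]3(C)CC[C@@H]([C@H](C)[C@@H](OC(C)=O)C[C@@H]4O[C@@]4(C)[C@H](OC(=O)CCl)C2)[C@@H]13 | intermediate
33 | CNP0415604.1 | C=C1[C@H]2C[C@H](OC(=O)CC)[C@@]3(C)CC[C@@H]([C@H](C)[C@@H](OC(C)=O)C[C@@H]4O[C@@]4(C)[C@H](O)C2)[C@@H]13 | target

**Step count and risks**

Total step count: 26. Longest linear sequence: 24 steps (steps 1–3 and 6–26; steps 4–5 make the side fragment).

Steps most likely to fail:

1. Step 21. The cycloaddition may be slower than a [1,5]-hydrogen shift of the (Z)-diene or than allene [2+2] or oligomerisation, or the allene may add to the other diene face. The fallback sets out from 25 and comes back at 27 and replaces the concerted thermal event by a stepwise, metal-triggered closure. A cationic monovalent gold phosphite complex, [(2,4-t-Bu2C6H3O)3P]AuCl/AgSbF6 (5 mol %), CH2Cl2, −20 °C to rt, would activate the allene; the enol-silane carbon C4 would close the cyclopentane at C16, and the resulting vinylgold carbon C15 would close the cyclohexane at C1 of the silyloxyallyl cation. The same acidic work-up then gives 27. No new isolable compound lies on this path.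

2. Step 20. Hydride transfer may go to the other enone or to the allene, or the enol-silane geometry may erode. The fallback sets out from 24 and comes back at 25. Conjugate reduction with LiBH(s-Bu)3 in THF at −78 °C (hydride to the unhindered methylene terminus, allene untouched) and NH4Cl quench would give the saturated α-methyl ketone F1 (both C4 epimers, irrelevant). Soft enolisation toward C4 with Et3SiOTf/Et3N in CH2Cl2 would then give 25, whose C3=C4 geometry would have to be checked before the cycloaddition.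

3. Step 26. The oxyphosphonium at the hindered carbinol next to the fully substituted epoxide carbon may not form or may eliminate instead of being displaced. The fallback sets out from 31 and comes back at 33. Dess–Martin oxidation would give the epoxy ketone F2, and reagent-controlled reduction with (S)-2-methyl-CBS-oxazaborolidine and catecholborane in toluene at −78 °C should give the (13R)-alcohol 33 directly.

Further compounds
F0 | step 21 | none | none
F1 | step 20 | fourteen-membered α-methyl enone (C4 epimers; 7R,8S,9S,13S) | O=C1/C=C/C[C@H](O[Si](C)(C)C(C)(C)C)/C(C)=C/C[C@H](OC(C)=O)[C@@H](C)[C@@H](C=C=C)CCC1C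
F2 | step 26 | 11,12-epoxy-13-ketone of the target skeleton (11S,12R) | C=C1[C@H]2C[C@H](OC(=O)CC)[C@@]3(C)CC[C@@H]([C@H](C)[C@@H](OC(C)=O)C[C@@H]4O[C@@]4(C)C(=O)C2)[C@@H]13
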